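Retrosynthesis: the two ester C–O bonds (O15–succinyl, O19–isovaleryl) are cut first, then the chain at C14–C15 and C13–C16 (methylalumination–hydroxymethylation of a C13≡C14 alkyne), at C12–C13 (acetylide alkylation) and at C9–C11 (Johnson–Claisen from a 7β-allylic alcohol).
Ring A is then opened at C1–C10: C10 with its methyl C20 is the para carbon of a 2,4-dimethylphenol whose oxygen is the future C7 position, whose ortho methyl is C17 and whose C5 carries the tether C4–C3–C2–C1, so a C1 mesylate can alkylate C10 and turn aromatic ring B into a cross-conjugated dienone.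
The tether is cut at C4–C19 (lactone enolate alkylation) and C3–C4 (arylacetic acid dianion plus a C1–C3 epoxide); the lactone carbonyl that serves both bonds ends as the C18 methyl.
Forward order: ring B is bought as an arene; the tether is built on it through a lactone; ring A closes in step 15; ring B is reduced and re-oxidized to the 8-en-7-one; the C9 chain is added by a [3,3] shift and extended; the acyl groups come last.
Stereochemistry: C2 from (S)-glycidyl trityl ether; C4 by enolate alkylation anti to the C2 substituent on the lactone; C10 from the chair of the ring closure (C2 and C4 substituents equatorial); C5 from Li/NH3 (trans fusion); C9 by suprafacial transfer from the 7β-hydroxyl set by Luche reduction; the 13E double bond by syn carboalumination.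

Key step: step 15

Remark: atoms carry labdane numbers throughout (C17 on C8, C18 and C19 on C4, C20 on C10; β is the face of C20). TBS = tert-butyldimethylsilyl, TIPS = triisopropylsilyl, Tr = triphenylmethyl, Bn = benzyl. Compounds 1 and 7 are taken as commercial. The C8 epimers formed in step 16 converge in step 17 and are not separated.

Step 1
Reactants: 1 2-(2,4-dimethylphenyl)acetic acid
Product: 2 2-(2,4-dimethyl-5-nitrophenyl)acetic acid
Conditions: HNO3 (1.05 equiv), H2SO4, 0 °C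
Reagents that add atoms: nitric acid, O[N+](=O)[O-]
Why: Electrophilic aromatic nitration should enter C7, the only position that is para to one methyl (on C10), ortho to the other (on C8) and not flanked on both sides, as in other 1,2,4-trialkylbenzenes.

Step 2
Reactants: 2 2-(2,4-dimethyl-5-nitrophenyl)acetic acid
Product: 3 2-(5-amino-2,4-dimethylphenyl)acetic acid
Conditions: H2 (1 atm), Pd/C, MeOH, rt
Reagents that add atoms: none
Why: Catalytic hydrogenation of a nitroarene to the aniline is standard and leaves the acid untouched.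

Step 3
Reactants: 3 2-(5-amino-2,4-dimethylphenyl)acetic acid
Product: 5 2-(5-hydroxy-2,4-dimethylphenyl)acetic acid, via diazonium salt 4 (not isolated)
Conditions: NaNO2, aq. H2SO4, 0 °C; then boiling aq. H2SO4
Reagents that add atoms: water, O
Why: Diazotization followed by hydrolysis of the diazonium salt in hot dilute acid (phenol synthesis from an aniline) places the C7 oxygen.

Step 4
Reactants: 5 2-(5-hydroxy-2,4-dimethylphenyl)acetic acid
Product: 6 2-[5-(benzyloxy)-2,4-dimethylphenyl]acetic acid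
Conditions: BnBr (1.1 equiv), NaOH (2.2 equiv), EtOH/H2O, 70 °C; then aq. HCl
Reagents that add atoms: benzyl bromide, BrCc1ccccc1
Why: Williamson ether synthesis on the phenolate, which in aqueous ethanol is far more nucleophilic than the carboxylate, so only the phenol should be benzylated.

Step 5
Reactants: 6 2-[5-(benzyloxy)-2,4-dimethylphenyl]acetic acid; 7 (S)-glycidyl trityl ether
Product: 10 (5S)-3-[5-(benzyloxy)-2,4-dimethylphenyl]-5-[(trityloxy)methyl]oxolan-2-one (C3 epimers), via dilithium enediolate 8 (not isolated), via hydroxy acid 9 (not isolated)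
Conditions: LiN(i-Pr)2 (2.2 equiv), THF, −78 → 0 °C; 7, 0 °C → rt; AcOH; then DCC, DMAP (cat.), CH2Cl2, rt
Reagents that add atoms: none
Why: Epoxide opening by the arylacetic acid dianion at the terminal carbon forms C3–C4 and a Steglich-type lactonization closes the ring without acid; C2 is carried over unchanged from the epoxide and the C4 epimers converge in step 6.

Step 6
Reactants: 10 (5S)-3-[5-(benzyloxy)-2,4-dimethylphenyl]-5-[(trityloxy)methyl]oxolan-2-one
Product: 12 (3R,5S)-3-[5-(benzyloxy)-2,4-dimethylphenyl]-3-[(benzyloxy)methyl]-5-[(trityloxy)methyl]oxolan-2-one, via lithium enolate 11 (not isolated)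
Conditions: LiN(i-Pr)2 (1.1 equiv), THF, −78 °C; BnOCH2Cl, −78 → −20 °C
Reagents that add atoms: benzyl chloromethyl ether, ClCOCc1ccccc1
Why: Enolate alkylation of a γ-substituted butyrolactone: the electrophile should enter anti to the bulky trityloxymethyl group on C2, which sets quaternary C4 with C19 trans to C1 (the lactone carbonyl is the future C18).

Step 7
Reactants: 12 (3R,5S)-3-[5-(benzyloxy)-2,4-dimethylphenyl]-3-[(benzyloxy)methyl]-5-[(trityloxy)methyl]oxolan-2-one
Product: 13 (3R,5S)-3-[5-(benzyloxy)-2,4-dimethylphenyl]-3-[(benzyloxy)methyl]-5-[(trityloxy)methyl]oxolan-2-ol (anomers)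
Conditions: i-Bu2AlH (1.2 equiv), CH2Cl2, −78 °C; aq. potassium sodium tartrate
Reagents that add atoms: none
Why: Partial reduction of a lactone to the lactol with i-Bu2AlH at low temperature is routine and stops at the hemiacetal.

Step 8
Reactants: 13 (3R,5S)-3-[5-(benzyloxy)-2,4-dimethylphenyl]-3-[(benzyloxy)methyl]-5-[(trityloxy)methyl]oxolan-2-ol
Product: 15 (2S,4S)-5-(benzyloxy)-4-[5-(benzyloxy)-2,4-dimethylphenyl]-4-methyl-1-(trityloxy)pentan-2-ol, via hydrazone 14 (not isolated)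
Conditions: N2H4·H2O, KOH, diethylene glycol, 130 °C then 200 °C
Reagents that add atoms: none
Why: Wolff–Kishner reduction (Huang-Minlon procedure) of the lactol through its open-chain aldehyde hydrazone turns the former lactone carbon into the C18 methyl and frees the C2 hydroxyl; the ethers and the non-enolizable quaternary centre tolerate the hot base.

Step 9
Reactants: 15 (2S,4S)-5-(benzyloxy)-4-[5-(benzyloxy)-2,4-dimethylphenyl]-4-methyl-1-(trityloxy)pentan-2-ol
Product: 16 (2S,4S)-5-(benzyloxy)-4-[5-(benzyloxy)-2,4-dimethylphenyl]-4-methyl-2-(triisopropylsilyloxy)-1-(trityloxy)pentane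
Conditions: i-Pr3SiOTf, 2,6-lutidine, CH2Cl2, 0 °C
Reagents that add atoms: triisopropylsilyl trifluoromethanesulfonate, CC(C)[Si](C(C)C)(C(C)C)OS(=O)(=O)C(F)(F)F
Why: Silylation of a hindered secondary alcohol with a silyl triflate and a hindered pyridine base; the robust TIPS ether is chosen so that it outlasts the primary TBS ether to be removed in step 25.

Step 10
Reactants: 16 (2S,4S)-5-(benzyloxy)-4-[5-(benzyloxy)-2,4-dimethylphenyl]-4-methyl-2-(triisopropylsilyloxy)-1-(trityloxy)pentane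
Product: 17 (2S,4S)-5-(benzyloxy)-4-[5-(benzyloxy)-2,4-dimethylphenyl]-4-methyl-2-(triisopropylsilyloxy)pentan-1-ol
Conditions: TsOH·H2O (cat.), MeOH/CH2Cl2, 0 °C
Reagents that add atoms: none
Why: Acid-catalysed solvolysis of the trityl ether (trityl cation trapped by methanol) should be much faster than cleavage of the secondary TIPS ether or of the benzyl ethers.

Step 11
Reactants: 17 (2S,4S)-5-(benzyloxy)-4-[5-(benzyloxy)-2,4-dimethylphenyl]-4-methyl-2-(triisopropylsilyloxy)pentan-1-ol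
Product: 18 (2S,4S)-5-(benzyloxy)-4-[5-(benzyloxy)-2,4-dimethylphenyl]-4-methyl-2-(triisopropylsilyloxy)pentyl methanesulfonate
Conditions: MsCl, Et3N, CH2Cl2, 0 °C
Reagents that add atoms: methanesulfonyl chloride, CS(=O)(=O)Cl
Why: Sulfonylation of the primary C1 alcohol (mesylation) installs the leaving group for ring closure.

Step 12
Reactants: 18 (2S,4S)-5-(benzyloxy)-4-[5-(benzyloxy)-2,4-dimethylphenyl]-4-methyl-2-(triisopropylsilyloxy)pentyl methanesulfonate
Product: 19 (2S,4S)-5-hydroxy-4-(5-hydroxy-2,4-dimethylphenyl)-4-methyl-2-(triisopropylsilyloxy)pentyl methanesulfonate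
Conditions: H2 (1 atm), Pd(OH)2/C, EtOAc/EtOH, rt
Reagents that add atoms: none
Why: Hydrogenolysis cleaves the aryl and the alkyl benzyl ether together, while the mesylate and the silyl ether are inert and the neutral phenol and alcohol do not displace the sulfonate.

Step 13
Reactants: 19 (2S,4S)-5-hydroxy-4-(5-hydroxy-2,4-dimethylphenyl)-4-methyl-2-(triisopropylsilyloxy)pentyl methanesulfonate
Product: 20 (2S,4S)-4-(2-bromo-3-hydroxy-4,6-dimethylphenyl)-5-hydroxy-4-methyl-2-(triisopropylsilyloxy)pentyl methanesulfonate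
Conditions: NBS (1.0 equiv), i-Pr2NH (cat.), CH2Cl2, −20 → 0 °C, dark
Reagents that add atoms: N-bromosuccinimide, O=C1CCC(=O)N1Br
Why: Electrophilic ortho-bromination of a phenol (amine-catalysed NBS) can only go to C6 because C8 and C10 carry methyl groups; the bromine will deny C6 a rearomatizing alkylation in step 15.

Step 14
Reactants: 20 (2S,4S)-4-(2-bromo-3-hydroxy-4,6-dimethylphenyl)-5-hydroxy-4-methyl-2-(triisopropylsilyloxy)pentyl methanesulfonate
Product: 21 (2S,4S)-4-[2-bromo-3-(TBSO)-4,6-dimethylphenyl]-5-(TBSO)-4-methyl-2-(TIPSO)pentyl methanesulfonate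
Conditions: t-BuMe2SiOTf (2.5 equiv), 2,6-lutidine, CH2Cl2, −78 → 0 °C
Reagents that add atoms: tert-butyldimethylsilyl trifluoromethanesulfonate, CC(C)(C)[Si](C)(C)OS(=O)(=O)C(F)(F)F
Why: Silylation with a silyl triflate masks the neopentyl C19 alcohol, whose alkoxide could otherwise displace the mesylate, and stores the phenol as a fluoride-labile aryl silyl ether.

Step 15
Reactants: 21 (2S,4S)-4-[2-bromo-3-(TBSO)-4,6-dimethylphenyl]-5-(TBSO)-4-methyl-2-(TIPSO)pentyl methanesulfonate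
Product: 23 6-bromo-19-(TBSO)-2α-(TIPSO)-11,12,13,14,15,16-hexanorlabda-5,8-dien-7-one, via ammonium phenolate 22 (not isolated)
Conditions: n-Bu4NF (1.05 equiv), THF (0.01 M), 0 → 40 °C
Reagents that add atoms: none
Why: Fluoride cleaves only the aryl O–Si bond and the phenolate 22 attacks the primary mesylate with its para carbon C10 in an intramolecular SN2 displacement; because C10 carries C20 it cannot rearomatize, so the C1–C10 bond, ring A, quaternary C10 and the cross-conjugated ring B dienone (C7 carbonyl, C17 on C8) form together. The closest known reaction type is the base- or fluoride-induced intramolecular para-C-alkylation of phenolates by alkyl sulfonates or halides (aryl participation) that gives fused or spiro cyclohexa-2,5-dienones. Ring A closes in the 6-exo-tet mode. C10 is set by the chair of the forming ring: with the 2α-silyloxy group and C18 equatorial and C19 axial, C1 bonds to the α face of C10 and C20 ends β, whereas the other face would force the silyloxy group, C18 and C20 to be syn-axial. The step needs para-carbon over ortho-carbon and oxygen alkylation: bromine at C6 leaves the ortho carbon no rearomatizing outlet, the oxygen cannot reach C1 without a meta bridge, the C19 oxygen is silylated, and high dilution suppresses intermolecular O-alkylation.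

Step 16
Reactants: 23 6-bromo-19-(TBSO)-2α-(TIPSO)-11,12,13,14,15,16-hexanorlabda-5,8-dien-7-one
Product: 24 19-(TBSO)-2α-(TIPSO)-11,12,13,14,15,16-hexanor-5α-labdan-7-one (C8 epimers)
Conditions: Li (excess), NH3(l)/THF, t-BuOH (2 equiv), −78 → −33 °C; then solid NH4Cl
Reagents that add atoms: none
Why: Dissolving-metal reduction cleaves the vinylic C–Br bond and reduces both enone double bonds in turn; protonation of the C5 β-carbanion should give the trans ring fusion (5α-H), and the silyl ethers are inert.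

Step 17
Reactants: 24 19-(TBSO)-2α-(TIPSO)-11,12,13,14,15,16-hexanor-5α-labdan-7-one
Product: 26 19-(TBSO)-2α-(TIPSO)-11,12,13,14,15,16-hexanor-5α-labd-8-en-7-one, via silyl enol ether 25 (not isolated)
Conditions: Me3SiCl, NaI, Et3N, MeCN, rt; then Pd(OAc)2 (1.1 equiv), MeCN, rt
Reagents that add atoms: none
Why: Saegusa–Ito oxidation: the more substituted (thermodynamic) silyl enol ether C7=C8 is oxidized by Pd(OAc)2 with β-hydride loss from C9, which restores the C8–C9 enone and erases the C8 stereocentre.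

Step 18
Reactants: 26 19-(TBSO)-2α-(TIPSO)-11,12,13,14,15,16-hexanor-5α-labd-8-en-7-one
Product: 27 19-(TBSO)-2α-(TIPSO)-11,12,13,14,15,16-hexanor-5α-labd-8-en-7β-ol
Conditions: NaBH4, CeCl3·7H2O, MeOH, −20 °C
Reagents that add atoms: none
Why: Luche reduction (1,2-selective): hydride should add axially from the α face, opposite to nothing larger than the axial C5–H, and give the pseudo-equatorial 7β-alcohol.

Step 19
Reactants: 27 19-(TBSO)-2α-(TIPSO)-11,12,13,14,15,16-hexanor-5α-labd-8-en-7β-ol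
Product: 30 ethyl 19-(TBSO)-2α-(TIPSO)-13,14,15,16-tetranorlabd-7-en-12-oate (9α-H), via mixed orthoester 28 (not isolated), via ketene acetal 29 (not isolated)
Conditions: MeC(OEt)3 (excess), EtCO2H (cat.), xylene, 140 °C
Reagents that add atoms: triethyl orthoacetate, CCOC(C)(OCC)OCC
Why: Johnson–Claisen rearrangement: the ketene acetal on the 7β-oxygen rearranges suprafacially, so the C9–C11 bond forms on the β face and the double bond moves to C7–C8.

Step 20
Reactants: 30 ethyl 19-(TBSO)-2α-(TIPSO)-13,14,15,16-tetranorlabd-7-en-12-oate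
Product: 31 19-(TBSO)-2α-(TIPSO)-13,14,15,16-tetranorlabd-7-en-12-ol
Conditions: LiAlH4, Et2O, 0 °C
Reagents that add atoms: none
Why: Hydride reduction of the ester to the primary alcohol; silyl ethers and the trisubstituted alkene are inert.

Step 21
Reactants: 31 19-(TBSO)-2α-(TIPSO)-13,14,15,16-tetranorlabd-7-en-12-ol
Product: 32 12-iodo-19-(TBSO)-2α-(TIPSO)-13,14,15,16-tetranorlabd-7-ene
Conditions: PPh3, I2, imidazole, CH2Cl2, 0 °C → rt
Reagents that add atoms: iodine, [I][I]
Why: Appel-type iodination of an unhindered primary alcohol under buffered conditions.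

Step 22
Reactants: 32 12-iodo-19-(TBSO)-2α-(TIPSO)-13,14,15,16-tetranorlabd-7-ene
Product: 33 19-(TBSO)-2α-(TIPSO)-15,16-dinorlabd-7-en-13-yne
Conditions: LiC≡CH·H2NCH2CH2NH2, DMSO, rt
Reagents that add atoms: lithium acetylide ethylenediamine complex, [Li+].[C-]#C.NCCN
Why: SN2 alkylation of lithium acetylide by the primary iodide in DMSO forms C12–C13.

Step 23
Reactants: 33 19-(TBSO)-2α-(TIPSO)-15,16-dinorlabd-7-en-13-yne
Product: 36 19-(TBSO)-2α-(TIPSO)-labda-7,13E-dien-15-ol, via alkenylalane 34 (not isolated), via lithium alanate 35 (not isolated)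
Conditions: Me3Al, Cp2ZrCl2 (cat.), CH2Cl2, 0 °C → rt; evaporate; n-BuLi, THF, −78 °C; (CH2O)n, → rt
Reagents that add atoms: trimethylaluminium, C[Al](C)C; paraformaldehyde (formaldehyde unit), C=O
Why: Negishi zirconium-catalysed carboalumination adds methyl and aluminium syn across the terminal alkyne (C16 on C13, E geometry), and the derived alanate adds to formaldehyde with retention to give the (E)-allylic alcohol.

Step 24
Reactants: 36 19-(TBSO)-2α-(TIPSO)-labda-7,13E-dien-15-ol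
Product: 37 methyl 19-(TBSO)-2α-(TIPSO)-labda-7,13E-dien-15-yl butanedioate
Conditions: MeO2C(CH2)2COCl, pyridine, DMAP (cat.), CH2Cl2, 0 °C
Reagents that add atoms: methyl 4-chloro-4-oxobutanoate, COC(=O)CCC(=O)Cl
Why: Acylation of the only free hydroxyl, a primary allylic alcohol, with an acid chloride under DMAP catalysis.

Step 25
Reactants: 37 methyl 19-(TBSO)-2α-(TIPSO)-labda-7,13E-dien-15-yl butanedioate
Product: 38 methyl 19-hydroxy-2α-(TIPSO)-labda-7,13E-dien-15-yl butanedioate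
Conditions: HF·pyridine, pyridine, THF, 0 °C → rt
Reagents that add atoms: none
Why: Fluoride cleavage of the primary TBS ether with buffered HF·pyridine should be much faster than cleavage of the secondary TIPS ether and leaves the esters alone.

Step 26
Reactants: 38 methyl 19-hydroxy-2α-(TIPSO)-labda-7,13E-dien-15-yl butanedioate
Product: 39 methyl 19-(3-methylbutanoyloxy)-2α-(TIPSO)-labda-7,13E-dien-15-yl butanedioate
Conditions: Me2CHCH2COCl, pyridine, DMAP, CH2Cl2, rt
Reagents that add atoms: 3-methylbutanoyl chloride, CC(C)CC(=O)Cl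
Why: DMAP-catalysed acylation of the hindered neopentyl C19 alcohol, the only free hydroxyl.

Step 27
Reactants: 39 methyl 19-(3-methylbutanoyloxy)-2α-(TIPSO)-labda-7,13E-dien-15-yl butanedioate
Product: 40 CNP0118741.1, methyl 2α-hydroxy-19-(3-methylbutanoyloxy)labda-7,13E-dien-15-yl butanedioate
Conditions: n-Bu4NF, AcOH (1:1), THF, rt
Reagents that add atoms: none
Why: Fluoride desilylation of the secondary TIPS ether, buffered with acetic acid so that the three esters survive; acyl migration from O19 to O2 would need a seven-membered transition state.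

Compound list
1 | 2-(2,4-dimethylphenyl)acetic acid | Cc1ccc(CC(=O)O)c(C)c1 | starting material
2 | 2-(2,4-dimethyl-5-nitrophenyl)acetic acid | Cc1cc(C)c(CC(=O)O)cc1[N+](=O)[O-] | intermediate
3 | 2-(5-amino-2,4-dimethylphenyl)acetic acid | Cc1cc(C)c(CC(=O)O)cc1N | intermediate
4 | 5-(carboxymethyl)-2,4-dimethylbenzenediazonium hydrogensulfate (not isolated) | Cc1cc(C)c(CC(=O)O)cc1[N+]#N.OS(=O)(=O)[O-] | intermediate
5 | 2-(5-hydroxy-2,4-dimethylphenyl)acetic acid | Cc1cc(C)c(CC(=O)O)cc1O | intermediate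
6 | 2-[5-(benzyloxy)-2,4-dimethylphenyl]acetic acid | Cc1cc(C)c(CC(=O)O)cc1OCc1ccccc1 | intermediate
7 | (S)-glycidyl trityl ether, (2S)-2-[(trityloxy)methyl]oxirane | C1[C@@H](COC(c2ccccc2)(c2ccccc2)c2ccccc2)O1 | starting material
8 | dilithium enediolate of 6 (not isolated) | [Li+].[Li+].[O-]C([O-])=Cc1cc(OCc2ccccc2)c(C)cc1C | intermediate
9 | (4S)-2-[5-(benzyloxy)-2,4-dimethylphenyl]-4-hydroxy-5-(trityloxy)pentanoic acid, C2 epimers (not isolated) | Cc1cc(C)c(cc1OCc1ccccc1)C(C(=O)O)C[C@H](O)COC(c1ccccc1)(c1ccccc1)c1ccccc1 | intermediate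
10 | (5S)-3-[5-(benzyloxy)-2,4-dimethylphenyl]-5-[(trityloxy)methyl]oxolan-2-one, C3 epimers | Cc1cc(C)c(cc1OCc1ccccc1)C1C[C@@H](COC(c2ccccc2)(c2ccccc2)c2ccccc2)OC1=O | intermediate
11 | lithium enolate of 10 (not isolated) | [Li+].[O-]C1=C(c2cc(OCc3ccccc3)c(C)cc2C)C[C@@H](COC(c2ccccc2)(c2ccccc2)c2ccccc2)O1 | intermediate
12 | (3R,5S)-3-[5-(benzyloxy)-2,4-dimethylphenyl]-3-[(benzyloxy)methyl]-5-[(trityloxy)methyl]oxolan-2-one | Cc1cc(C)c(cc1OCc1ccccc1)[C@@]1(COCc2ccccc2)C[C@@H](COC(c2ccccc2)(c2ccccc2)c2ccccc2)OC1=O | intermediate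
13 | (3R,5S)-3-[5-(benzyloxy)-2,4-dimethylphenyl]-3-[(benzyloxy)methyl]-5-[(trityloxy)methyl]oxolan-2-ol, anomers | Cc1cc(C)c(cc1OCc1ccccc1)[C@@]1(COCc2ccccc2)C[C@@H](COC(c2ccccc2)(c2ccccc2)c2ccccc2)OC1O | intermediate
14 | hydrazone of (2S,4S)-2-[5-(benzyloxy)-2,4-dimethylphenyl]-2-[(benzyloxy)methyl]-4-hydroxy-5-(trityloxy)pentanal (not isolated) | Cc1cc(C)c(cc1OCc1ccccc1)[C@@](C=NN)(COCc1ccccc1)C[C@H](O)COC(c1ccccc1)(c1ccccc1)c1ccccc1 | intermediate
15 | (2S,4S)-5-(benzyloxy)-4-[5-(benzyloxy)-2,4-dimethylphenyl]-4-methyl-1-(trityloxy)pentan-2-ol | Cc1cc(C)c(cc1OCc1ccccc1)[C@@](C)(COCc1ccccc1)C[C@H](O)COC(c1ccccc1)(c1ccccc1)c1ccccc1 | intermediate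
16 | (2S,4S)-5-(benzyloxy)-4-[5-(benzyloxy)-2,4-dimethylphenyl]-4-methyl-2-(triisopropylsilyloxy)-1-(trityloxy)pentane | Cc1cc(C)c(cc1OCc1ccccc1)[C@@](C)(COCc1ccccc1)C[C@H](O[Si](C(C)C)(C(C)C)C(C)C)COC(c1ccccc1)(c1ccccc1)c1ccccc1 | intermediate
17 | (2S,4S)-5-(benzyloxy)-4-[5-(benzyloxy)-2,4-dimethylphenyl]-4-methyl-2-(triisopropylsilyloxy)pentan-1-ol | Cc1cc(C)c(cc1OCc1ccccc1)[C@@](C)(COCc1ccccc1)C[C@H](O[Si](C(C)C)(C(C)C)C(C)C)CO | intermediate
18 | (2S,4S)-5-(benzyloxy)-4-[5-(benzyloxy)-2,4-dimethylphenyl]-4-methyl-2-(triisopropylsilyloxy)pentyl methanesulfonate | Cc1cc(C)c(cc1OCc1ccccc1)[C@@](C)(COCc1ccccc1)C[C@H](O[Si](C(C)C)(C(C)C)C(C)C)COS(C)(=O)=O | intermediate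
19 | (2S,4S)-5-hydroxy-4-(5-hydroxy-2,4-dimethylphenyl)-4-methyl-2-(triisopropylsilyloxy)pentyl methanesulfonate | Cc1cc(C)c(cc1O)[C@@](C)(CO)C[C@H](O[Si](C(C)C)(C(C)C)C(C)C)COS(C)(=O)=O | intermediate
20 | (2S,4S)-4-(2-bromo-3-hydroxy-4,6-dimethylphenyl)-5-hydroxy-4-methyl-2-(triisopropylsilyloxy)pentyl methanesulfonate | Cc1cc(C)c(c(Br)c1O)[C@@](C)(CO)C[C@H](O[Si](C(C)C)(C(C)C)C(C)C)COS(C)(=O)=O | intermediate
21 | (2S,4S)-4-[2-bromo-3-(tert-butyldimethylsilyloxy)-4,6-dimethylphenyl]-5-(tert-butyldimethylsilyloxy)-4-methyl-2-(triisopropylsilyloxy)pentyl methanesulfonate | Cc1cc(C)c(c(Br)c1O[Si](C)(C)C(C)(C)C)[C@@](C)(CO[Si](C)(C)C(C)(C)C)C[C@H](O[Si](C(C)C)(C(C)C)C(C)C)COS(C)(=O)=O | intermediate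
22 | tetrabutylammonium phenolate of 21 after loss of the aryl silyl group (not isolated) | Cc1cc(C)c(c(Br)c1[O-])[C@@](C)(CO[Si](C)(C)C(C)(C)C)C[C@H](O[Si](C(C)C)(C(C)C)C(C)C)COS(C)(=O)=O.CCCC[N+](CCCC)(CCCC)CCCC | intermediate
23 | 6-bromo-19-(tert-butyldimethylsilyloxy)-2α-(triisopropylsilyloxy)-11,12,13,14,15,16-hexanorlabda-5,8-dien-7-one (10β-methyl) | C1=C(C)C(=O)C(Br)=C2[C@@](C)(CO[Si](C)(C)C(C)(C)C)C[C@H](O[Si](C(C)C)(C(C)C)C(C)C)C[C@]12C | intermediate
24 | 19-(tert-butyldimethylsilyloxy)-2α-(triisopropylsilyloxy)-11,12,13,14,15,16-hexanor-5α-labdan-7-one, C8 epimers | C1C(C)C(=O)C[C@H]2[C@@](C)(CO[Si](C)(C)C(C)(C)C)C[C@H](O[Si](C(C)C)(C(C)C)C(C)C)C[C@]12C | intermediate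
25 | 7-(trimethylsilyloxy)-19-(tert-butyldimethylsilyloxy)-2α-(triisopropylsilyloxy)-11,12,13,14,15,16-hexanor-5α-labd-7-ene (not isolated) | C1C(C)=C(O[Si](C)(C)C)C[C@H]2[C@@](C)(CO[Si](C)(C)C(C)(C)C)C[C@H](O[Si](C(C)C)(C(C)C)C(C)C)C[C@]12C | intermediate
26 | 19-(tert-butyldimethylsilyloxy)-2α-(triisopropylsilyloxy)-11,12,13,14,15,16-hexanor-5α-labd-8-en-7-one | C1=C(C)C(=O)C[C@H]2[C@@](C)(CO[Si](C)(C)C(C)(C)C)C[C@H](O[Si](C(C)C)(C(C)C)C(C)C)C[C@]12C | intermediate
27 | 19-(tert-butyldimethylsilyloxy)-2α-(triisopropylsilyloxy)-11,12,13,14,15,16-hexanor-5α-labd-8-en-7β-ol | C1=C(C)[C@@H](O)C[C@H]2[C@@](C)(CO[Si](C)(C)C(C)(C)C)C[C@H](O[Si](C(C)C)(C(C)C)C(C)C)C[C@]12C | intermediate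
28 | 7β-O-(1,1-diethoxyethyl) mixed orthoester of 27 (not isolated) | C1=C(C)[C@@H](OC(C)(OCC)OCC)C[C@H]2[C@@](C)(CO[Si](C)(C)C(C)(C)C)C[C@H](O[Si](C(C)C)(C(C)C)C(C)C)C[C@]12C | intermediate
29 | 7β-O-(1-ethoxyvinyl) ketene acetal of 27 (not isolated) | C1=C(C)[C@@H](OC(=C)OCC)C[C@H]2[C@@](C)(CO[Si](C)(C)C(C)(C)C)C[C@H](O[Si](C(C)C)(C(C)C)C(C)C)C[C@]12C | intermediate
30 | ethyl 19-(tert-butyldimethylsilyloxy)-2α-(triisopropylsilyloxy)-13,14,15,16-tetranorlabd-7-en-12-oate (9α-H, side chain β) | CCOC(=O)C[C@H]1C(C)=CC[C@H]2[C@@](C)(CO[Si](C)(C)C(C)(C)C)C[C@H](O[Si](C(C)C)(C(C)C)C(C)C)C[C@]12C | intermediate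
31 | 19-(tert-butyldimethylsilyloxy)-2α-(triisopropylsilyloxy)-13,14,15,16-tetranorlabd-7-en-12-ol | OCC[C@H]1C(C)=CC[C@H]2[C@@](C)(CO[Si](C)(C)C(C)(C)C)C[C@H](O[Si](C(C)C)(C(C)C)C(C)C)C[C@]12C | intermediate
32 | 12-iodo-19-(tert-butyldimethylsilyloxy)-2α-(triisopropylsilyloxy)-13,14,15,16-tetranorlabd-7-ene | ICC[C@H]1C(C)=CC[C@H]2[C@@](C)(CO[Si](C)(C)C(C)(C)C)C[C@H](O[Si](C(C)C)(C(C)C)C(C)C)C[C@]12C | intermediate
33 | 19-(tert-butyldimethylsilyloxy)-2α-(triisopropylsilyloxy)-15,16-dinorlabd-7-en-13-yne | C#CCC[C@H]1C(C)=CC[C@H]2[C@@](C)(CO[Si](C)(C)C(C)(C)C)C[C@H](O[Si](C(C)C)(C(C)C)C(C)C)C[C@]12C | intermediate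
34 | (13E)-14-(dimethylalumanyl)-19-(tert-butyldimethylsilyloxy)-2α-(triisopropylsilyloxy)-15-norlabda-7,13-diene (not isolated) | C[Al](C)/C=C(\C)CC[C@H]1C(C)=CC[C@H]2[C@@](C)(CO[Si](C)(C)C(C)(C)C)C[C@H](O[Si](C(C)C)(C(C)C)C(C)C)C[C@]12C | intermediate
35 | lithium butyl(dimethyl)alanate of 34 (not isolated) | [Li+].CCCC[Al-](C)(C)/C=C(\C)CC[C@H]1C(C)=CC[C@H]2[C@@](C)(CO[Si](C)(C)C(C)(C)C)C[C@H](O[Si](C(C)C)(C(C)C)C(C)C)C[C@]12C | intermediate
36 | 19-(tert-butyldimethylsilyloxy)-2α-(triisopropylsilyloxy)-labda-7,13E-dien-15-ol | OC/C=C(\C)CC[C@H]1C(C)=CC[C@H]2[C@@](C)(CO[Si](C)(C)C(C)(C)C)C[C@H](O[Si](C(C)C)(C(C)C)C(C)C)C[C@]12C | intermediate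
37 | methyl 19-(tert-butyldimethylsilyloxy)-2α-(triisopropylsilyloxy)-labda-7,13E-dien-15-yl butanedioate | COC(=O)CCC(=O)OC/C=C(\C)CC[C@H]1C(C)=CC[C@H]2[C@@](C)(CO[Si](C)(C)C(C)(C)C)C[C@H](O[Si](C(C)C)(C(C)C)C(C)C)C[C@]12C | intermediate
38 | methyl 19-hydroxy-2α-(triisopropylsilyloxy)-labda-7,13E-dien-15-yl butanedioate | COC(=O)CCC(=O)OC/C=C(\C)CC[C@H]1C(C)=CC[C@H]2[C@@](C)(CO)C[C@H](O[Si](C(C)C)(C(C)C)C(C)C)C[C@]12C | intermediate
39 | methyl 19-(3-methylbutanoyloxy)-2α-(triisopropylsilyloxy)-labda-7,13E-dien-15-yl butanedioate | COC(=O)CCC(=O)OC/C=C(\C)CC[C@H]1C(C)=CC[C@H]2[C@@](C)(COC(=O)CC(C)C)C[C@H](O[Si](C(C)C)(C(C)C)C(C)C)C[C@]12C | intermediate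
40 | CNP0118741.1, methyl 2α-hydroxy-19-(3-methylbutanoyloxy)labda-7,13E-dien-15-yl butanedioate | COC(=O)CCC(=O)OC/C=C(\C)CC[C@H]1C(C)=CC[C@H]2[C@@](C)(COC(=O)CC(C)C)C[C@H](O)C[C@]12C | target

Total step count: 27.
Longest linear sequence: 27 steps (1 → 40); epoxide 7 is bought and enters in step 5.

Steps most likely to fail

Step 15 (ring closure). What may go wrong: displacement at the β-silyloxy primary carbon by the crowded para carbon may be slower than intermolecular O-alkylation, than elimination of methanesulfonate, or than bonding through the bromine-bearing ortho carbon. Fallback: set out from 21 and change the electrophile and the phenolate. A Finkelstein exchange (NaI, acetone, reflux) should give the primary iodide F1. CsF in DMF (rt → 50 °C, high dilution) then frees the caesium phenolate F2, whose para carbon displaces the softer and more reactive iodide. The product is dienone 23, where the route is rejoined.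

Step 13 (ortho-bromination). What may go wrong: C6 lies between the hydroxyl and the quaternary C4, so substitution there may stall while the reagent attacks the para carbon C10 in an ipso sense or the benzylic methyl groups. Fallback: set out from 19 and block C6 with the smaller chlorine, which also eases the compression against C4 during ring closure. SO2Cl2 with a catalytic secondary amine (i-Bu2NH, toluene, 0 °C) delivers chlorine ortho to the hydroxyl and should give the chlorophenol F3. Silylation as in step 14 gives the bis-silyl ether F4. n-Bu4NF as in step 15 releases the phenolate F5, which closes to the 6-chloro dienone F6. Li/NH3 as in step 16 removes chlorine as it would bromine, and the route is rejoined at ketone 24.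

Step 19 (Johnson–Claisen). What may go wrong: the new bond has to form on the β face next to the axial C20 methyl, so at 140 °C under acid the allylic C7–O bond may ionize (loss of the oxygen, diene formation) before the ketene acetal rearranges. Fallback: a Still–Wittig [2,3] shift under basic conditions at low temperature, followed by one-carbon homologation. From 27, KH and Bu3SnCH2I (THF) give the stannylmethyl ether F7. n-BuLi (THF, −78 °C) gives the α-lithio ether F8, which rearranges suprafacially to the 9β-hydroxymethyl 7-ene F9. Dess–Martin oxidation gives aldehyde F10 and Wittig methylenation (Ph3P=CH2, THF, −78 → 0 °C) gives the 9β-vinyl compound F11. Hydroboration of the vinyl group with 9-BBN (borane F12) and oxidation with NaOH/H2O2 give alcohol 31, where the route is rejoined.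

Further compounds
F1 | step 15 | (2S,4S)-4-[2-bromo-3-(tert-butyldimethylsilyloxy)-4,6-dimethylphenyl]-5-(tert-butyldimethylsilyloxy)-1-iodo-4-methyl-2-(triisopropylsilyloxy)pentane | Cc1cc(C)c(c(Br)c1O[Si](C)(C)C(C)(C)C)[C@@](C)(CO[Si](C)(C)C(C)(C)C)C[C@H](O[Si](C(C)C)(C(C)C)C(C)C)CI
F2 | step 15 | caesium phenolate of F1 after loss of the aryl silyl group | Cc1cc(C)c(c(Br)c1[O-])[C@@](C)(CO[Si](C)(C)C(C)(C)C)C[C@H](O[Si](C(C)C)(C(C)C)C(C)C)CI.[Cs+]
F3 | step 13 | (2S,4S)-4-(2-chloro-3-hydroxy-4,6-dimethylphenyl)-5-hydroxy-4-methyl-2-(triisopropylsilyloxy)pentyl methanesulfonate | Cc1cc(C)c(c(Cl)c1O)[C@@](C)(CO)C[C@H](O[Si](C(C)C)(C(C)C)C(C)C)COS(C)(=O)=O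
F4 | step 13 | (2S,4S)-4-[2-chloro-3-(tert-butyldimethylsilyloxy)-4,6-dimethylphenyl]-5-(tert-butyldimethylsilyloxy)-4-methyl-2-(triisopropylsilyloxy)pentyl methanesulfonate | Cc1cc(C)c(c(Cl)c1O[Si](C)(C)C(C)(C)C)[C@@](C)(CO[Si](C)(C)C(C)(C)C)C[C@H](O[Si](C(C)C)(C(C)C)C(C)C)COS(C)(=O)=O
F5 | step 13 | tetrabutylammonium phenolate of F4 after loss of the aryl silyl group | Cc1cc(C)c(c(Cl)c1[O-])[C@@](C)(CO[Si](C)(C)C(C)(C)C)C[C@H](O[Si](C(C)C)(C(C)C)C(C)C)COS(C)(=O)=O.CCCC[N+](CCCC)(CCCC)CCCC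
F6 | step 13 | 6-chloro-19-(tert-butyldimethylsilyloxy)-2α-(triisopropylsilyloxy)-11,12,13,14,15,16-hexanorlabda-5,8-dien-7-one | C1=C(C)C(=O)C(Cl)=C2[C@@](C)(CO[Si](C)(C)C(C)(C)C)C[C@H](O[Si](C(C)C)(C(C)C)C(C)C)C[C@]12C
F7 | step 19 | 7β-[(tributylstannyl)methoxy]-19-(tert-butyldimethylsilyloxy)-2α-(triisopropylsilyloxy)-11,12,13,14,15,16-hexanor-5α-labd-8-ene | C1=C(C)[C@@H](OC[Sn](CCCC)(CCCC)CCCC)C[C@H]2[C@@](C)(CO[Si](C)(C)C(C)(C)C)C[C@H](O[Si](C(C)C)(C(C)C)C(C)C)C[C@]12C
F8 | step 19 | 7β-(lithiomethoxy) analogue of F7 | C1=C(C)[C@@H](OC[Li])C[C@H]2[C@@](C)(CO[Si](C)(C)C(C)(C)C)C[C@H](O[Si](C(C)C)(C(C)C)C(C)C)C[C@]12C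
F9 | step 19 | 19-(tert-butyldimethylsilyloxy)-2α-(triisopropylsilyloxy)-12,13,14,15,16-pentanorlabd-7-en-11-ol (9α-H) | OC[C@H]1C(C)=CC[C@H]2[C@@](C)(CO[Si](C)(C)C(C)(C)C)C[C@H](O[Si](C(C)C)(C(C)C)C(C)C)C[C@]12C
F10 | step 19 | 19-(tert-butyldimethylsilyloxy)-2α-(triisopropylsilyloxy)-12,13,14,15,16-pentanorlabd-7-en-11-al | O=C[C@H]1C(C)=CC[C@H]2[C@@](C)(CO[Si](C)(C)C(C)(C)C)C[C@H](O[Si](C(C)C)(C(C)C)C(C)C)C[C@]12C
F11 | step 19 | 19-(tert-butyldimethylsilyloxy)-2α-(triisopropylsilyloxy)-13,14,15,16-tetranorlabda-7,11-diene | C=C[C@H]1C(C)=CC[C@H]2[C@@](C)(CO[Si](C)(C)C(C)(C)C)C[C@H](O[Si](C(C)C)(C(C)C)C(C)C)C[C@]12C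
F12 | step 19 | 9-borabicyclo[3.3.1]nonan-9-yl adduct at C12 of F11 | C(C[C@H]1C(C)=CC[C@H]2[C@@](C)(CO[Si](C)(C)C(C)(C)C)C[C@H](O[Si](C(C)C)(C(C)C)C(C)C)C[C@]12C)B1C2CCCC1CCC2
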